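The data are calculated from invented constants; the scatter is artificial.

- A small charge, 0.1 mol% of free catalyst, takes the substrate down at one pace in both runs: at 10.0 h, Wednesday's run holds 59.7 % and Thursday's 60.8 %. So I book the fraction left, and Thursday's last reading gives a drain of 0.0529 h⁻¹.

| flask | substrate | partner | free catalyst | second catalyst | remark | time |
|---|---|---|---|---|---|---|
| Wednesday's | 0.050 M | 1 equiv | 0.1 mol% | 5 mol% | the very flask that is asked about, followed so far |  |
| Thursday's | 0.050 M | 1 equiv | 0.1 mol% | 7.5 mol% | run made earlier |  |
| flask | 0.050 M | 1.00 equiv | 0.1 mol% | 5 mol% |  | 2.0 d |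

| run | time / h | substrate / % | target / % |
|---|---|---|---|
| Wednesday's | 0.667 | 96.3 | 0 |
| Wednesday's | 2.00 | 90.0 | 0.4 |
| Wednesday's | 3.00 | 85.8 | 0.1 |
| Wednesday's | 5.00 | 78.1 | 1.4 |
| Wednesday's | 8.00 | 66.9 | 2.1 |
| Wednesday's | 10.0 | 59.7 | 4.7 |
| Thursday's | 3.00 | 85.4 | 0.5 |
| Thursday's | 6.00 | 72.9 | 3.0 |
| Thursday's | 10.0 | 60.8 | 6.8 |
| Thursday's | 12.0 | 54.3 | 8.9 |
| Thursday's | 15.0 | 46.5 | 12.9 |
| Thursday's | 20.0 | 34.7 | 18.4 |

(each reading ± 0.5 percentage points)

- the numbers in the tables scatter with a standard deviation of 0.5 percentage points
- the reaction counts as stopped when no species that holds the substrate changes by six tenths of a point or more over the second half of the time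

- why nothing more happens at 2.0 d, or that something still does (no working catalyst is left / it is still moving / all of the substrate has reacted / the partner has run out first)
- share of the substrate used up at 2.0 d
- target at 2.0 d, in percent of the substrate charged

- Substrate and partner are charged one to one, so I keep the ledger in fractions of the substrate charge. In Thursday's run, what is neither substrate nor target is a stock in between, on average 39.6 % of the charge from 10.0 h to 20.0 h.
- Target at 10.0 h stands at 4.7 % on Wednesday and 6.8 % on Thursday, a ratio of 0.691 against 0.667 in second catalyst. I therefore scale by loading.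
- I assume each target takes one partner, so Thursday's partner averages 87.4 % of charge over that stretch.
- Target's gain, divided by stock and partner left and scaled to 5 mol%, gives the clearing constant 0.0223 h⁻¹, a pseudo-first-order constant for the stock at full partner.
- Ledger for the asked flask at 2.0 d: substrate left is 7.88 %. With full partner, target reaches 46.5 %.
- Partner then averages about 76.7 %, so the constant sags to 0.0171 h⁻¹ and target comes to 38.8 %. The stock holds 53.3 %.
- Substrate falls 20 percentage points over the second half, so I say it is still moving.
- The forecast says it is still moving, 91.3 % used and 42.5 % target, noting “its rate scales with second-catalyst loading”. My target is lower than that.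
- The asked flask gives it is still moving, 91.3 % used and 37.1 % target, with partner at 58.6 % of its charge and intermediate at 49.8 %. At that partner, the clearing constant stands at 0.0131 h⁻¹. In the neighbour charged with 0.250 equiv of partner, 50.2 % of that smaller charge remains, so the constant stands at 0.00280 h⁻¹, and that neighbour ends with 78.1 % intermediate and 11.4 % target.

    substrate + free catalyst → free catalyst + intermediate (k = 0.270 M⁻¹ s⁻¹)
    partner + second catalyst + intermediate → second catalyst + target (k = 0.0530 M⁻² s⁻¹)
    substrate + partner → uncatalysed product (k = 1.50 × 10⁻⁵ M⁻¹ s⁻¹)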